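**Assumption:** germacrane numbering is used (C1=C10 olefin, ketal C2, C3=C4, furan O on C5, lactone O on C6, ester on C8); the target is (2S,5S,6S,7R,8S), 1(10)Z.

## Retrosynthetic overview

1. Dihydrofuran ketal (last ring): target ⇐ macrocyclic (1(10)Z,3Z)-dienone 21 by desilylation and transannular ketalisation in MeOH.
2. Ten-membered ring: 21 ⇐ seco Z-vinyl iodide / Z-enal 19 by intramolecular Nozaki–Hiyama–Kishi coupling (C2–C3), then oxidation.
3. C7–C8 bond: 19 ⇐ bromomethyl butenolide 8 (C3–C7, C11–C13) + β,γ-unsaturated aldehyde 16 (C8–C10, C1, C2) by Zn-Barbier allylation, which sets C7 and C8 and gives the trans α-methylene lactone.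
4. 8 ⇐ (Z)-3-iodo-2-methylacrolein by Brown syn-alkoxyallylboration (sets C5, C6), then acrylate RCM (butenolide, first ring); 16 ⇐ but-3-yn-1-ol by ynoate syn-carbocupration (Z-C1=C10).
5. Ring order: butenolide/γ-lactone → ten-membered carbocycle → bridging 2,5-dihydrofuran ketal.

## Fragment A: bromomethyl butenolide 8 (C3–C7, C11–C13)

**Step 1**
Reactants: 1, prop-2-yn-1-ol
Product: 2, (Z)-3-iodo-2-methylprop-2-en-1-ol
Conditions: MeMgBr (3 equiv), CuI (10 mol%), THF, −10 °C → rt; then I2, −78 °C → rt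
Reagents that add atoms: methylmagnesium bromide, C[Mg]Br; iodine, II
Why: Alkoxide-directed Cu-catalysed anti-carbomagnesiation puts Me on the internal carbon and the chelated vinyl-Mg cis to CH2O, so iodinolysis gives the Z-iodide (I cis to CH2OH).

**Step 2**
Reactants: 2
Product: 3, (Z)-3-iodo-2-methylprop-2-enal
Conditions: activated MnO2, CH2Cl2, rt, dark; used crude
Reagents that add atoms: none
Why: Neutral allylic oxidation with MnO2 preserves the Z-vinyl iodide.

**Step 3**
Reactants: 3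
Product: 4, (1Z,3S,4S)-1-iodo-4-(methoxymethoxy)-2-methylhexa-1,5-dien-3-ol
Conditions: allyl methoxymethyl ether, s-BuLi, THF, −78 °C; (+)-Ipc2BOMe (from (−)-α-pinene); BF3·OEt2; then 3, −78 °C; NaOH/H2O2
Reagents that add atoms: allyl methoxymethyl ether, C=CCOCOC (as its (Z)-γ-(MOM-oxy)allyl-B(Ipc)2 reagent)
Why: Brown alkoxyallylboration through a chair transition state; the Z-γ-alkoxyallyl unit gives the syn (threo) diol monoether and the lIpc ligands direct Re-face attack, setting C5 (S) and C6 (S).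

**Step 4**
Reactants: 4
Product: 5, tert-butyl{[(1Z,3S,4S)-1-iodo-4-(methoxymethoxy)-2-methylhexa-1,5-dien-3-yl]oxy}dimethylsilane
Conditions: TBSOTf, 2,6-lutidine, CH2Cl2, −78 °C
Reagents that add atoms: TBSOTf, CC(C)(C)[Si](C)(C)OS(=O)(=O)C(F)(F)F
Why: Silylation of the C5 alcohol, which must stay masked until the last step.

**Step 5**
Reactants: 5
Product: 6, (3S,4S,5Z)-4-[(tert-butyldimethylsilyl)oxy]-6-iodo-5-methylhexa-1,5-dien-3-ol
Conditions: Me2BBr, CH2Cl2, −78 °C; then THF/sat. aq NaHCO3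
Reagents that add atoms: none
Why: Me2BBr cleaves the MOM acetal at −78 °C without touching the TBS ether or vinyl iodide, freeing only the C6 hydroxyl.

**Step 6**
Reactants: 6
Product: 7, (3S,4S,5Z)-4-[(tert-butyldimethylsilyl)oxy]-6-iodo-5-methylhexa-1,5-dien-3-yl 2-(bromomethyl)prop-2-enoate
Conditions: 2-(bromomethyl)acrylic acid, DCC, DMAP (5 mol%), CH2Cl2, 0 °C
Reagents that add atoms: 2-(bromomethyl)acrylic acid, OC(=O)C(=C)CBr
Why: Steglich esterification at low temperature with minimal DMAP (to limit N-alkylation by the allylic bromide) installs C11–C13 on O6.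

**Step 7**
Reactants: 7
Product: 8, (5S)-3-(bromomethyl)-5-{(1S,2Z)-1-[(tert-butyldimethylsilyl)oxy]-3-iodo-2-methylprop-2-en-1-yl}furan-2(5H)-one
Conditions: Grubbs II (5 mol%), CH2Cl2, 40 °C, 0.01 M
Reagents that add atoms: none
Why: Ring-closing metathesis of the vinyl group with the acrylate gives the butenolide (ethylene lost); the trisubstituted vinyl iodide is inert and no stereocentre is touched.

## Fragment B: aldehyde 16 (C8–C10, C1, C2)

**Step 8**
Reactants: 9, but-3-yn-1-ol
Product: 10, 1-[(but-3-yn-1-yloxy)methyl]-4-methoxybenzene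
Conditions: NaH, PMBCl, TBAI, THF, 0 °C → rt
Reagents that add atoms: 4-methoxybenzyl chloride, COc1ccc(CCl)cc1
Why: Williamson etherification protects the future C8 oxygen.

**Step 9**
Reactants: 10
Product: 11, methyl 5-[(4-methoxybenzyl)oxy]pent-2-ynoate
Conditions: n-BuLi, THF, −78 °C; ClCO2Me
Reagents that add atoms: methyl chloroformate, COC(=O)Cl
Why: Acylation of the lithium acetylide introduces C2.

**Step 10**
Reactants: 11
Product: 12, methyl (2Z)-5-[(4-methoxybenzyl)oxy]-3-methylpent-2-enoate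
Conditions: Me2CuLi (MeLi, CuI), THF, −78 °C; MeOH quench at −78 °C
Reagents that add atoms: lithium dimethylcuprate, C[Cu-]C.[Li+]
Why: Syn-carbocupration of the ynoate with cold protonation places the chain cis to the ester, giving the Z (nerol-type) C1=C10 olefin.

**Step 11**
Reactants: 12
Product: 13, (2Z)-5-[(4-methoxybenzyl)oxy]-3-methylpent-2-en-1-ol
Conditions: DIBAL-H (2.2 equiv), CH2Cl2, −78 °C
Reagents that add atoms: none
Why: 1,2-Reduction of the enoate to the allylic alcohol without touching the olefin geometry.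

**Step 12**
Reactants: 13
Product: 14, triethyl{[(2Z)-5-[(4-methoxybenzyl)oxy]-3-methylpent-2-en-1-yl]oxy}silane
Conditions: TESCl, imidazole, CH2Cl2, 0 °C
Reagents that add atoms: chlorotriethylsilane, CC[Si](Cl)(CC)CC
Why: The primary TES ether masks C2–OH and can later be oxidised directly.

**Step 13**
Reactants: 14
Product: 15, (3Z)-3-methyl-5-[(triethylsilyl)oxy]pent-3-en-1-ol
Conditions: DDQ, CH2Cl2/pH 7 buffer, 0 °C
Reagents that add atoms: none
Why: Oxidative PMB cleavage under buffered conditions leaves the TES ether intact.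

**Step 14**
Reactants: 15
Product: 16, (3Z)-3-methyl-5-[(triethylsilyl)oxy]pent-3-enal
Conditions: Dess–Martin periodinane, NaHCO3, CH2Cl2, 0 °C; used at once
Reagents that add atoms: none
Why: Buffered Dess–Martin oxidation gives the β,γ-unsaturated aldehyde without conjugation if used immediately.

## Fragment union and endgame

**Step 15**
Reactants: 8 and 16
Product: 17, (4R,5S)-5-{(1S,2Z)-1-[(tert-butyldimethylsilyl)oxy]-3-iodo-2-methylprop-2-en-1-yl}-4-{(1S,3Z)-1-hydroxy-3-methyl-5-[(triethylsilyl)oxy]pent-3-en-1-yl}-3-methylideneoxolan-2-one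
Conditions: Zn dust, THF/sat. aq NH4Cl (5:1), 0 °C → rt
Reagents that add atoms: none
Why: Barbier allylation in which the allylzinc attacks through C7 anti to the C6 substituent (trans lactone, 7R) via a chair transition state of an E-type allylmetal (anti adduct, 8S), forming C7–C8 and the α-methylene lactone.

**Step 16**
Reactants: 17
Product: 18, (1S,3Z)-1-{(2S,3R)-2-[(1S,2Z)-1-[(tert-butyldimethylsilyl)oxy]-3-iodo-2-methylprop-2-en-1-yl]-4-methylidene-5-oxooxolan-3-yl}-3-methyl-5-[(triethylsilyl)oxy]pent-3-en-1-yl 2-methylprop-2-enoate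
Conditions: methacrylic anhydride, Et3N, DMAP (cat.), CH2Cl2, 0 °C → rt
Reagents that add atoms: methacrylic anhydride, CC(=C)C(=O)OC(=O)C(C)=C
Why: DMAP-catalysed acylation of the only free hydroxyl (C8) with retention.

**Step 17**
Reactants: 18
Product: 19, (1S,3Z)-1-{(2S,3R)-2-[(1S,2Z)-1-[(tert-butyldimethylsilyl)oxy]-3-iodo-2-methylprop-2-en-1-yl]-4-methylidene-5-oxooxolan-3-yl}-3-methyl-5-oxopent-3-en-1-yl 2-methylprop-2-enoate
Conditions: (COCl)2, DMSO, CH2Cl2, −78 → −35 °C; then Et3N, −78 → −20 °C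
Reagents that add atoms: none
Why: Swern conditions cleave a primary TES ether in situ and oxidise it to the aldehyde while the secondary TBS ether survives, and the low temperature keeps the Z-enal and the C8 ester intact.

**Step 18**
Reactants: 19
Product: 20, (3aR,4S,6Z,9Z,11S,11aS)-11-[(tert-butyldimethylsilyl)oxy]-8-hydroxy-6,10-dimethyl-3-methylidene-2-oxo-2,3,3a,4,5,8,11,11a-octahydrocyclodeca[b]furan-4-yl 2-methylprop-2-enoate (mixture of C8-carbinol epimers, i.e. germacrane C2)
Conditions: CrCl2 (10 equiv), NiCl2 (0.2 equiv), degassed DMSO/THF, 3 mM, rt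
Reagents that add atoms: none
Why: Intramolecular Nozaki–Hiyama–Kishi macrocyclisation (C2–C3) is selective for vinyl iodide plus aldehyde, tolerates the lactone and esters, retains the trisubstituted Z-alkenyl geometry, and creates only a carbinol centre that is removed in the next step.

**Step 19**
Reactants: 20
Product: 21, (3aR,4S,6Z,9Z,11S,11aS)-11-[(tert-butyldimethylsilyl)oxy]-6,10-dimethyl-3-methylidene-2,8-dioxo-2,3,3a,4,5,8,11,11a-octahydrocyclodeca[b]furan-4-yl 2-methylprop-2-enoate
Conditions: Dess–Martin periodinane, NaHCO3, CH2Cl2, 0 °C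
Reagents that add atoms: none
Why: Neutral oxidation of the bis-allylic alcohol converges both epimers to the cross-conjugated Z,Z-dienone without β-elimination of the C8 ester.

**Step 20**
Reactants: 21
Product: 22, 2-deethoxy-2β-methoxyphantomolin (target)
Conditions: AcCl (0.5 equiv, generates HCl), MeOH, 0 °C → rt; NaHCO3 quench
Reagents that add atoms: methanol, CO
Why: Acidic methanolysis removes the TBS group, the C5 hydroxyl adds transannularly to the C2 ketone across the Z-enone, and MeOH traps the oxocarbenium as the methyl ketal; C2 can only be S because the oxygen bridge must span one face of the ring, and furan formation is blocked by strain.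

## Compound list

1 | prop-2-yn-1-ol | C#CCO | starting material
2 | (Z)-3-iodo-2-methylprop-2-en-1-ol | OC/C(C)=C\I | intermediate
3 | (Z)-3-iodo-2-methylprop-2-enal | O=C/C(C)=C\I | intermediate
4 | (1Z,3S,4S)-1-iodo-4-(methoxymethoxy)-2-methylhexa-1,5-dien-3-ol | I/C=C(C)\[C@H](O)[C@@H](OCOC)C=C | intermediate
5 | TBS ether of 4 | I/C=C(C)\[C@H](O[Si](C)(C)C(C)(C)C)[C@@H](OCOC)C=C | intermediate
6 | (3S,4S,5Z)-4-(TBS-oxy)-6-iodo-5-methylhexa-1,5-dien-3-ol | I/C=C(C)\[C@H](O[Si](C)(C)C(C)(C)C)[C@@H](O)C=C | intermediate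
7 | 2-(bromomethyl)acrylate of 6 | I/C=C(C)\[C@H](O[Si](C)(C)C(C)(C)C)[C@@H](OC(=O)C(=C)CBr)C=C | intermediate
8 | (5S)-3-(bromomethyl)-5-[(1S,2Z)-1-(TBS-oxy)-3-iodo-2-methylprop-2-en-1-yl]furan-2(5H)-one | I/C=C(C)\[C@H](O[Si](C)(C)C(C)(C)C)[C@H]1OC(=O)C(CBr)=C1 | intermediate
9 | but-3-yn-1-ol | C#CCCO | starting material
10 | 1-[(but-3-yn-1-yloxy)methyl]-4-methoxybenzene | C#CCCOCc1ccc(OC)cc1 | intermediate
11 | methyl 5-[(4-methoxybenzyl)oxy]pent-2-ynoate | COC(=O)C#CCCOCc1ccc(OC)cc1 | intermediate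
12 | methyl (2Z)-5-[(4-methoxybenzyl)oxy]-3-methylpent-2-enoate | COC(=O)/C=C(C)\CCOCc1ccc(OC)cc1 | intermediate
13 | (2Z)-5-[(4-methoxybenzyl)oxy]-3-methylpent-2-en-1-ol | OC/C=C(C)\CCOCc1ccc(OC)cc1 | intermediate
14 | TES ether of 13 | CC[Si](CC)(CC)OC/C=C(C)\CCOCc1ccc(OC)cc1 | intermediate
15 | (3Z)-3-methyl-5-(triethylsilyloxy)pent-3-en-1-ol | CC[Si](CC)(CC)OC/C=C(C)\CCO | intermediate
16 | (3Z)-3-methyl-5-(triethylsilyloxy)pent-3-enal | CC[Si](CC)(CC)OC/C=C(C)\CC=O | intermediate
17 | Barbier adduct (5S,6S,7R,8S; C8–OH, α-methylene trans-lactone) | O[C@@H](C/C(C)=C\CO[Si](CC)(CC)CC)[C@H]1C(=C)C(=O)O[C@@H]1[C@@H](O[Si](C)(C)C(C)(C)C)/C(C)=C\I | intermediate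
18 | C8 methacrylate of 17 | C=C(C)C(=O)O[C@@H](C/C(C)=C\CO[Si](CC)(CC)CC)[C@H]1C(=C)C(=O)O[C@@H]1[C@@H](O[Si](C)(C)C(C)(C)C)/C(C)=C\I | intermediate
19 | seco Z-enal / Z-vinyl iodide | C=C(C)C(=O)O[C@@H](C/C(C)=C\C=O)[C@H]1C(=C)C(=O)O[C@@H]1[C@@H](O[Si](C)(C)C(C)(C)C)/C(C)=C\I | intermediate
20 | macrocyclic C2 carbinol (C2 epimers), C5–OTBS | C=C(C)C(=O)O[C@H]1C/C(C)=C\C(O)/C=C(C)\[C@H](O[Si](C)(C)C(C)(C)C)[C@H]2OC(=O)C(=C)[C@@H]21 | intermediate
21 | macrocyclic (1(10)Z,3Z)-dienone, C5–OTBS | C=C(C)C(=O)O[C@H]1C/C(C)=C\C(=O)/C=C(C)\[C@H](O[Si](C)(C)C(C)(C)C)[C@H]2OC(=O)C(=C)[C@@H]21 | intermediate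
22 | 2-deethoxy-2β-methoxyphantomolin | C=C(C)C(=O)O[C@H]1C/C(C)=C\[C@@]2(OC)C=C(C)[C@H](O2)[C@H]2OC(=O)C(=C)[C@@H]21 | target

## Step count and risks

Total steps: 20. Longest linear sequence: 13 (steps 1–7 or 8–14, then 15–20).

Steps most likely to fail:

1. **Step 18 (NHK closure of the ten-membered ring).** Fallback: close the ring by Pd-catalysed carbonylative Stille macrocyclisation instead. Fragment B is remade as (Z)-3-methyl-4-(tributylstannyl)but-3-enal; after the Barbier and acylation steps, vinyl iodide + vinylstannane + CO give dienone 21 directly, with C2 coming from CO.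
2. **Step 15 (Barbier union: γ-selectivity, C8 configuration, labile β,γ-unsaturated aldehyde).** Fallback: if the C8 epimer dominates, replace Step 16 by a Mitsunobu esterification with methacrylic acid (PPh3, DIAD), which installs the ester with inversion.
3. **Step 7 (RCM of the bromomethyl acrylate; also the DMAP-sensitive Step 6).** Fallback: acylate 6 with acryloyl chloride, close the unsubstituted butenolide by RCM, then add C13 by Morita–Baylis–Hillman hydroxymethylation (aq. HCHO, imidazole) and Appel bromination to reach 8.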